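The dawn run holds more J against its G than the noon run, 0.254 against 0.0882 at 5.00 min, and dawn charges twice the equivalents of L, with more G as well, so L is the first setting we turn.

| flask | G | L | E | remark | time |
|---|---|---|---|---|---|
| noon | 3.4 × 10⁻⁴ M | 1.3 equiv | 0.60 equiv | run made earlier |  |
| midnight | 7.5 × 10⁻⁴ M | 1.3 equiv | 0.60 equiv | run made earlier |  |
| dawn | 5.0 × 10⁻⁴ M | 2.6 equiv | 0.60 equiv | run made earlier |  |
| flask | 5.0 × 10⁻⁴ M | 1.30 equiv | 0.600 equiv |  | 40 min |

| run | time / min | J / % | G / % |
|---|---|---|---|
| noon | 0.500 | 6 | 87 |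
| noon | 1.50 | 9 | 80 |
| noon | 5.00 | 6 | 68 |
| noon | 15.0 | 8 | 53 |
| noon | 50.0 | 4 | 37 |
| midnight | 0.500 | 10 | 80 |
| midnight | 1.50 | 11 | 72 |
| midnight | 5.00 | 8 | 52 |
| midnight | 15.0 | 8 | 40 |
| midnight | 50.0 | 8 | 31 |
| dawn | 0.500 | 15 | 79 |
| dawn | 1.50 | 16 | 71 |
| dawn | 5.00 | 15 | 59 |
| dawn | 15.0 | 12 | 41 |
| dawn | 50.0 | 8 | 33 |

(each reading ± 1.5 percentage points)

- time up to 40 min at which J stands highest
- the amount of J, in percent of the G charged, at that time

By hand, if J stands in balance with G and L, more L equivalents should raise J against G in step with the L concentration, and more G at fixed equivalents should do the same, since it brings more L along; midnight against noon shows this second turn, 0.154 against 0.0882 at the same time. Both turns meet in one quantity, which over the readings from 1.50 min on averages 217 M⁻¹: the balance number, J over G divided by the L concentration charged.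

balance number = (J / G) / L

At 0.500 min it reads lower, 143 M⁻¹, which we take to mean that J is still catching up there, and afterwards we expect it to follow G down.

E, the last setting, stays at 0.60 equiv in these runs, and the G lost beyond J at the last readings is 59.0%, 61.0% and 59.0% of the charge, which we read as one G lost per E, with E as the limiting reagent of that loss.

For the flask we take G as 76.0%, the noon and midnight mean at 1.50 min, and place the peak between 0.500 min and 1.50 min:

J = 217 M⁻¹ × 6.50 × 10⁻⁴ M × 76.0% = 10.7%

The forecast, which reasons that “The peak height rises with L concentration”, gives less: 9.5% (8% to 11.5%) at 1.5 min (0.7 min to 4 min).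

The flask gives 9.21% at 1.28 min.

    G ⇌ Q (K = 0.00953, k = 0.0453 s⁻¹)
    L + Q ⇌ J (K = 21000 M⁻¹, k = 1020 M⁻¹ s⁻¹)
    E + Q → X (k = 2780 M⁻¹ s⁻¹)
    E ⇌ Z (K = 3.47, k = 0.146 s⁻¹)

In the flask, L + Q ⇌ J relaxes by itself, both ways together, with a half-life of 1.01 s at 40.0 min, short against the 40 min allowed, and the balance number, taken with the L still there, stands at 194 M⁻¹ at the best time and 200 M⁻¹ at 40.0 min, beside our reading of 217 M⁻¹. In the neighbouring flask with 2.0 × 10⁻⁴ M of G, our reading times its charged L and its 47.6% of G gives 2.69% of J, and at 40.0 min that flask holds 2.43%.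

(The numbers in the tables were generated by integration from invented constants, and the scatter is random.)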